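Start from slowness: substrate reaches target by way of intermediate A, and while it lingers, the target already made can react with it.

substrate 0.24 M; time 2.5 d

    intermediate A ⇌ intermediate B (K1 = 0.43, k1 = 0.33 h⁻¹)
    2 substrate → homo dimer (k2 = 0.047 M⁻¹ h⁻¹)
    substrate + target → side product B (k3 = 1.2 M⁻¹ h⁻¹)
    intermediate B → side product A (k4 = 0.13 h⁻¹)
    intermediate A → target (k5 = 2.8 h⁻¹)
    substrate ⇌ intermediate A (K6 = 0.55, k6 = 4.0 h⁻¹)

- the state of affairs at 2.5 d: stopped, and by what, or still going (all of the substrate has reacted / forward and back rates have come level / it is still moving)
- amount of target at 2.5 d, in percent of the substrate charged
- amount of side product B at 2.5 d, in percent of the substrate charged
- amount of target if the flask were left three thousand times as long, in percent of the substrate charged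

- percentages count the substrate that a species holds: one homo dimer or side product B counts as two
- a step written with two of one species runs at k times the square of its concentration and takes two of it each time
- the reaction counts as stopped when no species that holds the substrate changes by six tenths of a point or more over the second half of the time
- run time (flask): 2.5 d

First find the real pace of that road, leaving aside intermediate B and the homo dimer. Intermediate A falls back to substrate at 7.27 h⁻¹ and goes on to target at 2.8 h⁻¹, so it returns more readily than it advances, and 27.8 % of it passes. Substrate therefore drains to target at 1.11 h⁻¹, a half-life of 0.624 h, far shorter than the 2.5 d allowed. Expect a stopped flask, and since the one step that takes target needs substrate, expect the same figure after the long wait.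

Divide the drain by the constant of the side step, 1.2 M⁻¹ h⁻¹, to get 0.927 M. Call this the even level: the target concentration at which substrate goes as fast to side product B as to target, a selectivity factor in molar units. Substrate cancels from that comparison, so the side route's share against the main route is simply target over even level. The charge of 0.24 M lies below the even level, so the main route stays ahead.

Now reckon the yield two ways. First, let the full charge go down the main road and let target be eaten along the way: this gives 88.1 %. Second, count substrate: the ratio climbs evenly from zero, so side product B, counted by its two substrates, comes to target times target over even level, and this plus target equals the charge. That gives 82.4 %.

The two part, and the first one cheats: each side turn also eats a substrate, so the main road carries less than the charge, namely the mean of charge and target. Put that into the first way and it gives 81.2 %, which is my figure for target, with the remainder shared among the side products.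

The forecast says all of the substrate has reacted, with target 80 %, side product B 17 % and 80 % after the long wait. Its ground is that “the main loss is substrate meeting target late in the run”. Its target stands under mine.

The flask gives all of the substrate has reacted, with target 80.4 %, side product B 17.4 % and 80.4 % after the long wait. Substrate stood at 0.361 % of its charge by 0.250 d. Now take the even level to the neighbour flask charged with 0.096 M, and run the same reckoning: it gives 91.1 % of target. That neighbour flask holds 90.0 % of target.

Its constants belong to no real substance; what happens was integrated by code.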